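**Plan**

- Retrosynthesis: the C2 acetate comes from the 2α,3α-diol (selective acylation), and the C7=C8 alkene from a C7 ketone (enol triflate reduction). Both rings are then opened together by cutting C5–C10 and C8–C9 (intramolecular Diels–Alder reaction of an acyclic 2-silyloxy triene). The triene is cut at C5=C6 (olefination), C9–C11 (Negishi coupling), C10–CH3/C9–I (carboalumination) and C1–C2 (propargylation).
- Enabling feature: ring B (C5–C6–C7–C8–C9–C10) is a cyclohexene fused to ring A along C5–C10. C5–C10 and C8–C9 are the two σ-bonds of a [4+2] adduct of the diene C5=C6–C7=C8 with the dienophile C9=C10, and the ring-A atoms C1–C4 are the tether. The target alkene (C7=C8) lies one bond away from the adduct alkene (C6=C7), so the diene carries a silyloxy group on C7.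
- Forward: a C1–C10 chain from (S)-pantolactone is joined to a C11–C16 chain from (R)-monomethyl 3-methylglutarate, the diene is attached at C5, and one thermal step closes ring A and ring B together. Ring B is then adjusted (ketone to C7=C8 alkene).
- Stereochemistry: C3 and C13 are bought. C2 comes from 1,2-induction by C3. C5, C9 and C10 arise in the cycloaddition, controlled by C2/C3 (face), the E-alkene (C9/C10 cis) and the anti transition state (trans ring fusion).

Key step: step 13

Remark: all intermediates carry the labdane atom numbers of the target (ring A: C1–C5, C10; ring B: C5–C10; side chain C11–C16; C17 on C8; C20 on C10). Both starting materials are taken as commercial single enantiomers. The C8 configuration of the cycloadduct is irrelevant because C8 becomes sp2 in step 14.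

**Route**

Step 1
Reactants: 1 (S)-pantolactone
Product: 2 (2S)-2,4-dihydroxy-N-methoxy-N,3,3-trimethylbutanamide
Conditions: MeNH(OMe)·HCl, i-PrMgCl, THF, −20 → 0 °C
Reagents that add atoms: N,O-dimethylhydroxylamine hydrochloride, CNOC.Cl
Why: Aminolysis of the lactone by the magnesium amide (Weinreb amide formation) opens the ring without touching the C3 stereocentre, freeing the C5 hydroxyl and making C2 an aldehyde precursor.

Step 2
Reactants: 2 (2S)-2,4-dihydroxy-N-methoxy-N,3,3-trimethylbutanamide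
Product: 3 (2S)-N-methoxy-N,3,3-trimethyl-2,4-bis(triethylsilyloxy)butanamide
Conditions: Et3SiCl, imidazole, DMF, 0 → 23 °C
Reagents that add atoms: chlorotriethylsilane, CC[Si](Cl)(CC)CC
Why: Standard silylation protects both hydroxyls, giving a non-chelating C3 ether for step 4 and a primary silyl ether that can be oxidised selectively in step 10.

Step 3
Reactants: 3 (2S)-N-methoxy-N,3,3-trimethyl-2,4-bis(triethylsilyloxy)butanamide
Product: 4 (2S)-3,3-dimethyl-2,4-bis(triethylsilyloxy)butanal
Conditions: i-Bu2AlH, THF, −78 °C; aq. Rochelle salt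
Reagents that add atoms: none
Why: Hydride reduction of a Weinreb amide stops at the chelated tetrahedral intermediate and should release the α-silyloxy aldehyde on work-up without epimerisation.

Step 4
Reactants: 4 (2S)-3,3-dimethyl-2,4-bis(triethylsilyloxy)butanal
Product: 5 (4R,5S)-6,6-dimethyl-5,7-bis(triethylsilyloxy)hept-1-yn-4-ol
Conditions: allenylboronic acid pinacol ester, (PhO)2P(O)OH (10 mol %), 4 Å MS, PhMe, 0 → 23 °C; aq. work-up
Reagents that add atoms: allenylboronic acid pinacol ester, C=C=CB1OC(C)(C)C(C)(C)O1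
Why: Brønsted-acid-catalysed propargylation (SE2′ allenylboration through a closed six-membered transition state) should set the C2 carbinol anti to the C3 silyloxy group by the Cornforth/Felkin–Anh preference, attack occurring on the face away from the quaternary C4.

Step 5
Reactants: 5 (4R,5S)-6,6-dimethyl-5,7-bis(triethylsilyloxy)hept-1-yn-4-ol
Product: 6 (4R,5S)-6,6-dimethyl-4,5,7-tris(triethylsilyloxy)hept-1-yne
Conditions: Et3SiOTf, 2,6-lutidine, CH2Cl2, −78 °C
Reagents that add atoms: triethylsilyl trifluoromethanesulfonate, CC[Si](CC)(CC)OS(=O)(=O)C(F)(F)F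
Why: Silyl triflate with a hindered base silylates the hindered secondary C2 alcohol cleanly.

Step 6
Reactants: 6 (4R,5S)-6,6-dimethyl-4,5,7-tris(triethylsilyloxy)hept-1-yne
Product: 8 (1E,4R,5S)-1-iodo-2,6,6-trimethyl-4,5,7-tris(triethylsilyloxy)hept-1-ene, via alkenylalane 7 (not isolated)
Conditions: Me3Al, Cp2ZrCl2 (20 mol %), CH2Cl2, 0 → 23 °C; then I2, THF, −30 → 0 °C
Reagents that add atoms: trimethylaluminium, C[Al](C)C; iodine, II
Why: Zirconium-catalysed methylalumination (Negishi carboalumination) adds CH3–Al syn across the terminal alkyne with methyl on the internal carbon (C10), and iodinolysis with retention fixes the E geometry that later becomes the cis C9/C10 relationship.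

Step 7
Reactants: 9 (3R)-5-methoxy-3-methyl-5-oxopentanoic acid
Product: 11 (4S)-4-methyloxan-2-one, via hydroxy acid 10 (not isolated)
Conditions: LiOH (1.0 equiv), then LiBH4, THF, 0 → 50 °C; then aq. HCl
Reagents that add atoms: none
Why: Borohydride reduces only the ester of the carboxylate salt and acidification lactonises the hydroxy acid, so the bought stereocentre (the future C13) is carried over unchanged.

Step 8
Reactants: 11 (4S)-4-methyloxan-2-one
Product: 13 methyl (3R)-5-iodo-3-methylpentanoate, via silyl ester 12 (not isolated)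
Conditions: Me3SiI, CH2Cl2, 23 °C; then MeOH
Reagents that add atoms: iodotrimethylsilane, C[Si](C)(C)I; methanol, CO
Why: Iodide opens the silyl-activated lactone at the O–CH2 carbon (SN2 dealkylation) and methanolysis of the silyl ester in the acidic medium should give the iodo ester.

Step 9
Reactants: 13 methyl (3R)-5-iodo-3-methylpentanoate; 8 (1E,4R,5S)-1-iodo-2,6,6-trimethyl-4,5,7-tris(triethylsilyloxy)hept-1-ene
Product: 15 methyl (3S,6E,9R,10S)-3,7,11,11-tetramethyl-9,10,12-tris(triethylsilyloxy)dodec-6-enoate, via alkylzinc iodide 14 (not isolated)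
Conditions: 13, Zn dust, LiCl, THF, 40 °C; then 8, Pd(PPh3)4 (5 mol %), THF, 50 °C
Reagents that add atoms: none
Why: Negishi sp3–sp2 cross-coupling of the ester-bearing alkylzinc iodide with the alkenyl iodide proceeds with retention of alkene geometry and joins C9 to C11.

Step 10
Reactants: 15 methyl (3S,6E,9R,10S)-3,7,11,11-tetramethyl-9,10,12-tris(triethylsilyloxy)dodec-6-enoate
Product: 16 methyl (3S,6E,9R,10S)-3,7,11,11-tetramethyl-12-oxo-9,10-bis(triethylsilyloxy)dodec-6-enoate
Conditions: (COCl)2, DMSO, CH2Cl2, −78 → −30 °C; then Et3N, −78 → 0 °C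
Reagents that add atoms: none
Why: Under Swern conditions a primary triethylsilyl ether is cleaved and oxidised in one operation while secondary silyl ethers survive, unveiling the non-enolisable C5 aldehyde.

Step 11
Reactants: 16 methyl (3S,6E,9R,10S)-3,7,11,11-tetramethyl-12-oxo-9,10-bis(triethylsilyloxy)dodec-6-enoate
Product: 17 methyl (3S,6E,9R,10S,12E)-3,7,11,11-tetramethyl-14-oxo-9,10-bis(triethylsilyloxy)hexadeca-6,12-dienoate
Conditions: diethyl (2-oxobutyl)phosphonate, NaH, THF, 0 → 23 °C
Reagents that add atoms: diethyl (2-oxobutyl)phosphonate, CCOP(=O)(CC(=O)CC)OCC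
Why: Horner–Wadsworth–Emmons olefination with a β-ketophosphonate should give the (E)-enone (C5=C6), the aldehyde having no α-hydrogen.

Step 12
Reactants: 17 methyl (3S,6E,9R,10S,12E)-3,7,11,11-tetramethyl-14-oxo-9,10-bis(triethylsilyloxy)hexadeca-6,12-dienoate
Product: 18 methyl (3S,6E,9R,10S,12E,14Z)-3,7,11,11-tetramethyl-9,10,14-tris(triethylsilyloxy)hexadeca-6,12,14-trienoate
Conditions: Et3SiOTf, Et3N, CH2Cl2, −20 → 0 °C
Reagents that add atoms: triethylsilyl trifluoromethanesulfonate, CC[Si](CC)(CC)OS(=O)(=O)C(F)(F)F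
Why: Soft enolisation and O-silylation of the ethyl ketone (only the C8 hydrogens are available) should give the (Z)-silyl dienol ether, a 2-silyloxydiene with the C17 methyl on the outside.

Step 13
Reactants: 18 methyl (3S,6E,9R,10S,12E,14Z)-3,7,11,11-tetramethyl-9,10,14-tris(triethylsilyloxy)hexadeca-6,12,14-trienoate
Product: 20 methyl (13S)-7-oxo-2α,3α-bis(triethylsilyloxy)-8βH-labdan-15-oate, via cycloadduct enol ether 19 (not isolated)
Conditions: PhMe (0.01 M), 2,6-di-tert-butyl-4-methylphenol, 190 °C, sealed tube; then K2CO3, MeOH, 0 °C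
Reagents that add atoms: none
Why: Heating should trigger a concerted, slightly asynchronous intramolecular [4+2] cycloaddition in which the 2-silyloxydiene C5=C6–C7(OSiEt3)=C8 adds suprafacially to the trisubstituted C9=C10 alkene, forming C5–C10 and C8–C9 in one event; the closest known reaction type is the thermal intramolecular Diels–Alder reaction of silyloxy-substituted 1,3,9-decatrienes to trans-fused octalones with an angular methyl group. Ring B closes as the six-membered cycloadduct itself, and ring A closes in the fused mode as the six-membered ring spanned by the tether C1–C4, whose ends C5 and C10 are joined by one of the new bonds. C9 and C10 are set together by the E-alkene (side chain and C20 methyl cis), and C5 by the anti, chair-like transition state that places H-5 trans to the C10 methyl. The absolute sense of all three comes from the tether stereocentres, because only one chair keeps the C2 silyloxy group equatorial (C3 silyloxy axial), the other forcing it into 1,3-diaxial contact with the C10 and C4 methyl groups; C8 is formed too but is erased in step 14. The step needs facial selectivity, secured by C2/C3 as described, and anti-over-syn selectivity (trans ring fusion), which rests on the tendency of decatrienes with an alkyl group on the internal dienophile carbon to react through the anti transition state and is the least secure point of the route. Methanolysis of the silyl enol ether, which leaves the alkyl silyl ethers intact, then gives the C7 ketone with the C8 methyl equilibrated to the equatorial position.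

Step 14
Reactants: 20 methyl (13S)-7-oxo-2α,3α-bis(triethylsilyloxy)-8βH-labdan-15-oate
Product: 22 methyl (13S)-2α,3α-bis(triethylsilyloxy)-7-(trifluoromethylsulfonyloxy)labd-7-en-15-oate, via potassium enolate 21 (not isolated)
Conditions: KN(SiMe3)2 (0.95 equiv), THF, −78 → 0 °C; then PhNTf2, 0 → 23 °C
Reagents that add atoms: N-phenylbis(trifluoromethanesulfonimide), O=S(=O)(N(c1ccccc1)S(=O)(=O)C(F)(F)F)C(F)(F)F
Why: Equilibration with a deficiency of base should give the thermodynamic enolate towards C8 (tetrasubstituted and directed away from the ring fusion, as in a trans-2-decalone), which is trapped as the enol triflate.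

Step 15
Reactants: 22 methyl (13S)-2α,3α-bis(triethylsilyloxy)-7-(trifluoromethylsulfonyloxy)labd-7-en-15-oate
Product: 23 methyl (13S)-2α,3α-bis(triethylsilyloxy)labd-7-en-15-oate
Conditions: Pd(OAc)2 (5 mol %), PPh3, HCO2H, n-Bu3N, DMF, 60 °C
Reagents that add atoms: none
Why: Palladium-catalysed formate reduction of the alkenyl triflate replaces the triflate by hydrogen without moving the double bond, giving the C7=C8 alkene.

Step 16
Reactants: 23 methyl (13S)-2α,3α-bis(triethylsilyloxy)labd-7-en-15-oate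
Product: 24 methyl (13S)-2α,3α-dihydroxylabd-7-en-15-oate
Conditions: HF·pyridine, pyridine, THF, 0 → 23 °C
Reagents that add atoms: none
Why: Fluoride cleaves both secondary triethylsilyl ethers while the ester and the trisubstituted alkene are inert.

Step 17
Reactants: 24 methyl (13S)-2α,3α-dihydroxylabd-7-en-15-oate
Product: 25 methyl (13S)-2α-acetoxy-3α-hydroxylabd-7-en-15-oate
Conditions: Ac2O (1.2 equiv), pyridine, CH2Cl2, 0 °C
Reagents that add atoms: acetic anhydride, CC(=O)OC(C)=O
Why: Acylation of the equatorial 2α-hydroxyl should outpace that of the axial, neopentyl 3α-hydroxyl next to the gem-dimethyl carbon (steric differentiation of a cis-diol), and the equatorial acetate is also the more stable regioisomer.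

**Compound list**

1 | (S)-pantolactone, (3S)-3-hydroxy-4,4-dimethyloxolan-2-one | CC1(C)COC(=O)[C@H]1O | starting material
2 | (2S)-2,4-dihydroxy-N-methoxy-N,3,3-trimethylbutanamide | CON(C)C(=O)[C@@H](O)C(C)(C)CO | intermediate
3 | (2S)-N-methoxy-N,3,3-trimethyl-2,4-bis(triethylsilyloxy)butanamide | CON(C)C(=O)[C@@H](O[Si](CC)(CC)CC)C(C)(C)CO[Si](CC)(CC)CC | intermediate
4 | (2S)-3,3-dimethyl-2,4-bis(triethylsilyloxy)butanal | O=C[C@@H](O[Si](CC)(CC)CC)C(C)(C)CO[Si](CC)(CC)CC | intermediate
5 | (4R,5S)-6,6-dimethyl-5,7-bis(triethylsilyloxy)hept-1-yn-4-ol | C#CC[C@@H](O)[C@@H](O[Si](CC)(CC)CC)C(C)(C)CO[Si](CC)(CC)CC | intermediate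
6 | (4R,5S)-6,6-dimethyl-4,5,7-tris(triethylsilyloxy)hept-1-yne | C#CC[C@@H](O[Si](CC)(CC)CC)[C@@H](O[Si](CC)(CC)CC)C(C)(C)CO[Si](CC)(CC)CC | intermediate
7 | [(1E,4R,5S)-2,6,6-trimethyl-4,5,7-tris(triethylsilyloxy)hept-1-en-1-yl]dimethylalane (not isolated) | C[Al](C)/C=C(\C)C[C@@H](O[Si](CC)(CC)CC)[C@@H](O[Si](CC)(CC)CC)C(C)(C)CO[Si](CC)(CC)CC | intermediate
8 | (1E,4R,5S)-1-iodo-2,6,6-trimethyl-4,5,7-tris(triethylsilyloxy)hept-1-ene | I/C=C(\C)C[C@@H](O[Si](CC)(CC)CC)[C@@H](O[Si](CC)(CC)CC)C(C)(C)CO[Si](CC)(CC)CC | intermediate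
9 | (3R)-5-methoxy-3-methyl-5-oxopentanoic acid, (R)-monomethyl 3-methylglutarate | OC(=O)C[C@@H](C)CC(=O)OC | starting material
10 | (3S)-5-hydroxy-3-methylpentanoic acid (formed as its lithium salt, not isolated) | OC(=O)C[C@@H](C)CCO | intermediate
11 | (4S)-4-methyloxan-2-one | O=C1C[C@@H](C)CCO1 | intermediate
12 | trimethylsilyl (3R)-5-iodo-3-methylpentanoate (not isolated) | C[Si](C)(C)OC(=O)C[C@@H](C)CCI | intermediate
13 | methyl (3R)-5-iodo-3-methylpentanoate | COC(=O)C[C@@H](C)CCI | intermediate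
14 | [(3R)-5-methoxy-3-methyl-5-oxopentyl]zinc iodide (not isolated) | COC(=O)C[C@@H](C)CC[Zn]I | intermediate
15 | methyl (3S,6E,9R,10S)-3,7,11,11-tetramethyl-9,10,12-tris(triethylsilyloxy)dodec-6-enoate | COC(=O)C[C@@H](C)CC/C=C(\C)C[C@@H](O[Si](CC)(CC)CC)[C@@H](O[Si](CC)(CC)CC)C(C)(C)CO[Si](CC)(CC)CC | intermediate
16 | methyl (3S,6E,9R,10S)-3,7,11,11-tetramethyl-12-oxo-9,10-bis(triethylsilyloxy)dodec-6-enoate | COC(=O)C[C@@H](C)CC/C=C(\C)C[C@@H](O[Si](CC)(CC)CC)[C@@H](O[Si](CC)(CC)CC)C(C)(C)C=O | intermediate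
17 | methyl (3S,6E,9R,10S,12E)-3,7,11,11-tetramethyl-14-oxo-9,10-bis(triethylsilyloxy)hexadeca-6,12-dienoate | COC(=O)C[C@@H](C)CC/C=C(\C)C[C@@H](O[Si](CC)(CC)CC)[C@@H](O[Si](CC)(CC)CC)C(C)(C)/C=C/C(=O)CC | intermediate
18 | methyl (3S,6E,9R,10S,12E,14Z)-3,7,11,11-tetramethyl-9,10,14-tris(triethylsilyloxy)hexadeca-6,12,14-trienoate | COC(=O)C[C@@H](C)CC/C=C(\C)C[C@@H](O[Si](CC)(CC)CC)[C@@H](O[Si](CC)(CC)CC)C(C)(C)/C=C/C(O[Si](CC)(CC)CC)=C/C | intermediate
19 | methyl (13S)-2α,3α,7-tris(triethylsilyloxy)-8αH-labd-6-en-15-oate (5α-H, 9α-H, 10β-CH3, 8β-CH3; not isolated) | COC(=O)C[C@@H](C)CC[C@H]1[C@@H](C)C(O[Si](CC)(CC)CC)=C[C@H]2C(C)(C)[C@H](O[Si](CC)(CC)CC)[C@H](O[Si](CC)(CC)CC)C[C@]12C | intermediate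
20 | methyl (13S)-7-oxo-2α,3α-bis(triethylsilyloxy)-8βH-labdan-15-oate (5α-H, 9α-H, 10β-CH3, 8α-CH3) | COC(=O)C[C@@H](C)CC[C@H]1[C@H](C)C(=O)C[C@H]2C(C)(C)[C@H](O[Si](CC)(CC)CC)[C@H](O[Si](CC)(CC)CC)C[C@]12C | intermediate
21 | potassium C7 enolate (C7=C8) of 20 (not isolated) | COC(=O)C[C@@H](C)CC[C@H]1C(C)=C([O-])C[C@H]2C(C)(C)[C@H](O[Si](CC)(CC)CC)[C@H](O[Si](CC)(CC)CC)C[C@]12C.[K+] | intermediate
22 | methyl (13S)-2α,3α-bis(triethylsilyloxy)-7-(trifluoromethylsulfonyloxy)labd-7-en-15-oate | COC(=O)C[C@@H](C)CC[C@H]1C(C)=C(OS(=O)(=O)C(F)(F)F)C[C@H]2C(C)(C)[C@H](O[Si](CC)(CC)CC)[C@H](O[Si](CC)(CC)CC)C[C@]12C | intermediate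
23 | methyl (13S)-2α,3α-bis(triethylsilyloxy)labd-7-en-15-oate | COC(=O)C[C@@H](C)CC[C@H]1C(C)=CC[C@H]2C(C)(C)[C@H](O[Si](CC)(CC)CC)[C@H](O[Si](CC)(CC)CC)C[C@]12C | intermediate
24 | methyl (13S)-2α,3α-dihydroxylabd-7-en-15-oate | COC(=O)C[C@@H](C)CC[C@H]1C(C)=CC[C@H]2C(C)(C)[C@H](O)[C@H](O)C[C@]12C | intermediate
25 | methyl (13S)-2α-acetoxy-3α-hydroxylabd-7-en-15-oate | COC(=O)C[C@@H](C)CC[C@H]1C(C)=CC[C@H]2C(C)(C)[C@H](O)[C@H](OC(C)=O)C[C@]12C | target

**Summary**

Total step count: 17. Longest linear sequence: 15 steps (steps 1–6, then 9–17).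

Steps most likely to fail:

1. Step 13. The cycloaddition may show poor anti/syn discrimination (cis ring fusion), or the silyl dienol ether may decompose at the temperature an unactivated trisubstituted dienophile needs. The fallback gives the dienophile an ester at C11, so that the cycloaddition is electronically matched and ester-endo (trans-fused) directed; it sets out from 8 and returns at 23. Palladium-catalysed methoxycarbonylation of 8 (Pd(OAc)2, PPh3, CO, MeOH, Et3N) would give the (E)-enoate F1. Oxidation, olefination and silylation as in steps 10–12 would give aldehyde F2, enone F3 and silyloxy triene F4. Heating (PhMe, about 130 °C) should give the trans-fused cycloadduct enol ether F5, and methanolysis the keto ester F6. Enolate triflation and formate reduction as in steps 14–15 would give enol triflate F7 and the Δ7 ester F8. i-Bu2AlH at −78 °C would give aldehyde F9. Wittig reaction (NaN(SiMe3)2) with phosphonium bromide F10, made from methyl (3R)-4-bromo-3-methylbutanoate and PPh3, would give the (Z)-alkene F11. Diimide reduction of its disubstituted alkene would return to 23.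

2. Step 14. Enolate formation may leak towards C6 (regiochemical scrambling), which after reduction would give the C6=C7 alkene, and the ester may compete for base. The fallback replaces enolate chemistry by an anti-elimination; it sets out from 20 and returns at 23. LiBH(s-Bu)3 should attack the ketone from the equatorial side to give the axial 7α-alcohol F12. POCl3 in pyridine should then eliminate through the anti-periplanar axial H-8β to give the trisubstituted alkene 23.

3. Step 4. The 1,2-asymmetric induction in the allenylboration may erode, giving the wrong C2 epimer. The fallback sets C2 by reagent-controlled epoxidation; it sets out from 1 and returns at 6. i-Bu2AlH would reduce 1 to pantolactol F13, and Ph3P=CH2 would open it to the allylic diol F14. Sharpless epoxidation (Ti(Oi-Pr)4, L-(+)-diisopropyl tartrate, t-BuOOH), for which F14 is the fast-reacting enantiomer, should give the erythro epoxy diol F15. Lithium acetylide–ethylenediamine in DMSO would open the epoxide at C1 to the alkyne triol F16, and Et3SiOTf with 2,6-lutidine would give 6.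

Further compounds
F1 | step 13 | methyl (2E,5R,6S)-3,7,7-trimethyl-5,6,8-tris(triethylsilyloxy)oct-2-enoate | COC(=O)/C=C(\C)C[C@@H](O[Si](CC)(CC)CC)[C@@H](O[Si](CC)(CC)CC)C(C)(C)CO[Si](CC)(CC)CC
F2 | step 13 | methyl (2E,5R,6S)-3,7,7-trimethyl-8-oxo-5,6-bis(triethylsilyloxy)oct-2-enoate | COC(=O)/C=C(\C)C[C@@H](O[Si](CC)(CC)CC)[C@@H](O[Si](CC)(CC)CC)C(C)(C)C=O
F3 | step 13 | methyl (2E,5R,6S,8E)-3,7,7-trimethyl-10-oxo-5,6-bis(triethylsilyloxy)dodeca-2,8-dienoate | COC(=O)/C=C(\C)C[C@@H](O[Si](CC)(CC)CC)[C@@H](O[Si](CC)(CC)CC)C(C)(C)/C=C/C(=O)CC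
F4 | step 13 | methyl (2E,5R,6S,8E,10Z)-3,7,7-trimethyl-5,6,10-tris(triethylsilyloxy)dodeca-2,8,10-trienoate | COC(=O)/C=C(\C)C[C@@H](O[Si](CC)(CC)CC)[C@@H](O[Si](CC)(CC)CC)C(C)(C)/C=C/C(O[Si](CC)(CC)CC)=C/C
F5 | step 13 | methyl 2α,3α,7-tris(triethylsilyloxy)-8αH-12,13,14,15,16-pentanorlabd-6-en-11-oate | COC(=O)[C@H]1[C@@H](C)C(O[Si](CC)(CC)CC)=C[C@H]2C(C)(C)[C@H](O[Si](CC)(CC)CC)[C@H](O[Si](CC)(CC)CC)C[C@]12C
F6 | step 13 | methyl 7-oxo-2α,3α-bis(triethylsilyloxy)-8βH-12,13,14,15,16-pentanorlabdan-11-oate | COC(=O)[C@H]1[C@H](C)C(=O)C[C@H]2C(C)(C)[C@H](O[Si](CC)(CC)CC)[C@H](O[Si](CC)(CC)CC)C[C@]12C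
F7 | step 13 | methyl 2α,3α-bis(triethylsilyloxy)-7-(trifluoromethylsulfonyloxy)-12,13,14,15,16-pentanorlabd-7-en-11-oate | COC(=O)[C@H]1C(C)=C(OS(=O)(=O)C(F)(F)F)C[C@H]2C(C)(C)[C@H](O[Si](CC)(CC)CC)[C@H](O[Si](CC)(CC)CC)C[C@]12C
F8 | step 13 | methyl 2α,3α-bis(triethylsilyloxy)-12,13,14,15,16-pentanorlabd-7-en-11-oate | COC(=O)[C@H]1C(C)=CC[C@H]2C(C)(C)[C@H](O[Si](CC)(CC)CC)[C@H](O[Si](CC)(CC)CC)C[C@]12C
F9 | step 13 | 2α,3α-bis(triethylsilyloxy)-12,13,14,15,16-pentanorlabd-7-en-11-al | O=C[C@H]1C(C)=CC[C@H]2C(C)(C)[C@H](O[Si](CC)(CC)CC)[C@H](O[Si](CC)(CC)CC)C[C@]12C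
F10 | step 13 | [(2R)-4-methoxy-2-methyl-4-oxobutyl]triphenylphosphonium bromide | COC(=O)C[C@@H](C)C[P+](c1ccccc1)(c1ccccc1)c1ccccc1.[Br-]
F11 | step 13 | methyl (11Z,13R)-2α,3α-bis(triethylsilyloxy)labda-7,11-dien-15-oate | COC(=O)C[C@@H](C)/C=C\[C@H]1C(C)=CC[C@H]2C(C)(C)[C@H](O[Si](CC)(CC)CC)[C@H](O[Si](CC)(CC)CC)C[C@]12C
F12 | step 14 | methyl (13S)-7α-hydroxy-2α,3α-bis(triethylsilyloxy)-8βH-labdan-15-oate | COC(=O)C[C@@H](C)CC[C@H]1[C@H](C)[C@H](O)C[C@H]2C(C)(C)[C@H](O[Si](CC)(CC)CC)[C@H](O[Si](CC)(CC)CC)C[C@]12C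
F13 | step 4 | (3S)-4,4-dimethyloxolane-2,3-diol (anomeric mixture) | CC1(C)COC(O)[C@H]1O
F14 | step 4 | (3R)-2,2-dimethylpent-4-ene-1,3-diol | C=C[C@@H](O)C(C)(C)CO
F15 | step 4 | (1S)-2,2-dimethyl-1-[(2R)-oxiran-2-yl]propane-1,3-diol | OCC(C)(C)[C@H](O)[C@H]1CO1
F16 | step 4 | (4R,5S)-6,6-dimethylhept-1-yne-4,5,7-triol | C#CC[C@@H](O)[C@@H](O)C(C)(C)CO
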